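## Analysis of the target

Target 21 is 2,5,6-tribromo-1-methylindole-3-carbaldehyde, a planar 1-methylindole. Its pyrrole ring carries bromine at C2 and a formyl group at C3, and its benzo ring carries bromine at C5 and C6, so C4 and C7 are the only ring CH positions left. There is no stereocenter; the problem is purely one of regiochemistry on nine ring atoms.

The sensitive groups are three. The aldehyde is open to organometallics and strong nucleophiles. The C2–Br bond, conjugated with the 3-formyl group, is a vinylogous acyl bromide and open to addition–elimination by amines, alkoxides or chloride. The aryl bromides exchange with alkyllithiums and insert into low-valent palladium or copper.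

Two features make the synthesis hard. Adjacent bromines at C5 and C6 with C4 and C7 free cannot be obtained by brominating a simple 1-methylindole, because C3 and C2 react first. And C2 of a 3-formylindole is the electrophilic β-carbon of a vinylogous amide, so electrophilic bromination there runs against the polarity, while bromination by deprotonation is simple only as long as no aryl bromide is present. The order of halogen introduction therefore matters as much as the method.

The strategy rests on one structural feature. The C5–C6 unit with its two identical substituents corresponds to a symmetric alkyne carrying two groups that can be replaced ipso. C4 and C7 correspond to the two CH termini of a diene laid across the C3a–C7a bond, which is the diene of a 2-pyranone fused to the pyrrole; its lactone bridge leaves as carbon dioxide.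

## Retrosynthetic reasoning

**C5–Br and C6–Br.** These are cut first in 21, back to the carbon–silicon bonds of 19. Silicon marks exactly these two carbons for ipso attack, so the position of the aryl halogens is decided by where the silyl groups sit, not by the directing effects of the indole. Putting this exchange last means no aryl bromide ever meets an organolithium. The forward reaction has to replace both silyl groups by electrophilic bromination while leaving C4, C7 and the aldehyde alone.

**C2–Br.** This bond is cut next, from 19 back to 15. With C3 acylated, C2 cannot be brominated as a nucleophile, but its hydrogen is the most acidic on the ring and lies next to the formyl group. The forward step is therefore a deprotonation guided by the temporarily masked aldehyde, followed by a bromine transfer. It is placed before the aryl bromines exist, so that the strong base finds only C–H and C–Si bonds.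

**C3–CHO.** The formyl carbon is removed from 15 to give 13. C3 is the most nucleophilic carbon of 13, so a Vilsmeier formylation needs no control element. The formyl group then serves three later purposes: it blocks C3, it deactivates the pyrrole ring toward the final electrophilic bromination, and it supplies the directing group for the C2 metalation.

**The benzo ring (key disconnection).** C4–C5 and C6–C7 of 13 are cut together. This leads to the fused pyranone 10 as the four-carbon diene and the symmetric disilyl alkyne 11 as the two-carbon partner, with the lactone bridge restored. Cutting here and not in the pyrrole ring avoids any need for a pre-made 1,2,4,5-tetrasubstituted benzene. Two skeletal bonds and the carbocycle are gained in one operation, and the symmetry of 11 removes any regiochemical question. The forward reaction must be a [4+2] addition across the two CH termini of 10 followed by decarboxylative cycloreversion.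

**The lactone of 10.** The ring O–C(=O) bond is cut to give the formyl acid 8. In the forward direction the formyl oxygen closes onto the activated carboxyl group and the methylene proton is lost, an enol lactonization that sets up the quinodimethane-type diene.

**Ester and N-methyl.** Acid 8 comes from ester 7 by hydrolysis, and the N–CH3 bond of 7 is cut to give the NH pyrrole 6. Methylating at this stage, when the 2-formyl group has made N–H far more acidic than the ester methylene, lets a weak base do the job without C-alkylation.

**C2–CHO of the pyrrole.** The formyl carbon of 6 is removed to give 4. In a 3-alkyl NH-pyrrole the α-position next to the substituent is the preferred site of formylation.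

**C3–CH2 of the pyrrole.** The side chain of 4 is traced through the N-silyl compound 3 to pyrrole 1 and diazo ester 2. The bulky silyl group on nitrogen shields both α-positions, so the carbenoid from 2 is steered to C3; the silyl group is then removed.

## Alternatives that were turned down

**Alternative 1:** The disconnection is C3–C3a of the pyrrole ring. An N-aryl enaminal, (E)-3-[(4,5-dibromo-2-iodophenyl)(methyl)amino]prop-2-enal A2, would be closed by an intramolecular Heck-type reaction under palladium catalysis with a phosphine and a base. The aryl carbon that bore iodine bonds to the enaminal α-carbon and gives 5,6-dibromo-1-methylindole-3-carbaldehyde A1.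
- For it: the route is short; the formyl group arrives with the ring; both aryl bromines come from a simple aniline; and oxidative addition prefers C–I over C–Br by a wide margin.
- Against it: A1 still lacks the C2 bromine. That bromine must then be introduced on a substrate with two aryl bromides and a deactivating 3-formyl group, where electrophilic bromination is mismatched and lithiation is excluded, so a special zinc amide metalation would be needed. The catalyst must also leave two C–Br bonds untouched during a 5-endo closure that is not fast.
- Comparison: on step economy this alternative is clearly stronger, by roughly half the number of steps. The chosen route offers in its place a C2 bromination carried out by ordinary lithiation on a halogen-free indole. Its halogen pattern is written by a cycloaddition and does not depend on the chemoselectivity of a metal among three carbon–halogen bonds. The same disilyl intermediate 13 could also serve other halogen patterns.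

**Alternative 2:** The disconnection is C3a–C4, preceded by C7–C7a. Mucobromic acid A5 would be attached through its carboxyl-derived carbon to C2 of 1-methylpyrrole A6 and adjusted to (Z)-2,3-dibromo-4-(1-methylpyrrol-2-yl)but-2-enal A4. Under acid, pyrrole C3 attacks the aldehyde carbon, and loss of water aromatizes the new ring to 5,6-dibromo-1-methylindole A3.
- For it: both adjacent bromines are bought in a cheap four-carbon unit, and the key step is a simple cyclodehydration with no regiochemical doubt.
- Against it: turning A5 into A4 requires a C2-selective alkylation of A6, reduction of one terminus to a methylene group beside two vinylic bromides, and retention of the Z geometry. All of this must be done with an acid-sensitive pyrrole and an enal that polymerizes easily. After A3, the formyl group is easy to add, but the C2 bromine must again be introduced in the presence of aryl bromides.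
- Comparison: the step count would be similar to the chosen route, and the benzannulation itself is arguably simpler than a forced cycloaddition. The chosen route offers stable, well-defined intermediates up to the key step and a solved order of halogen introduction.

**Alternative 3:** The disconnection is N1–C2. 4,5-Dibromo-2-(2,2-dibromovinyl)-N-methylaniline A8 would cyclize under copper catalysis with a phosphate base. The nitrogen displaces the vinylic bromine cis to the ring and gives 2,5,6-tribromo-1-methylindole A7 with the second vinylic bromine left at C2. A Vilsmeier formylation would then finish 21.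
- For it: this is the most direct answer to the hardest substituent. The C2 bromine is a by-product of ring closure, only one step follows, and the route is the shortest of all. On directness and step economy it is the strongest of the four.
- Against it: the adjacent aryl bromines are not made but presupposed, in an ortho-amino benzaldehyde with a 1,2,4,5 pattern that has to be secured beforehand. Copper must distinguish the vinylic C–Br from two aryl C–Br bonds and must not couple the reactive C2–Br of the product further. The final formylation passes through a 2-bromo-3-iminium ion in which chloride can displace bromide by addition–elimination. 2-Bromoindoles are also acid-labile.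
- Comparison: the chosen route is longer. In return, no C–Br bond ever sees a transition metal, the C5/C6 pattern is built, not bought, and the acid-labile 2-bromoindole stage is avoided because C2 is brominated only after C3 is acylated.

Key step: step 7

Remark on the chemistry (assumption): iminium salts 5 and 14 are written as chlorides; 12 is racemic and drawn as one enantiomer; 16, 17 and 18 are racemic at the carbinol carbon; 20 is drawn as the 5-bromo-6-silyl isomer, and the opposite order of exchange would converge on 21 as well.

## Route

**Step 1**
Reactants: 1 1-(triisopropylsilyl)pyrrole; 2 ethyl diazoacetate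
Product: 3 ethyl 2-[1-(triisopropylsilyl)pyrrol-3-yl]acetate
Conditions: Rh2(OAc)4 (1 mol %), 1 (3 equiv), CH2Cl2, rt, 2 added over 8 h by syringe pump
Reagents that add atoms: none
Why: Metal-carbenoid C–H functionalization of an electron-rich pyrrole; the triisopropylsilyl group shields both α-positions, so the electrophilic carbenoid should attack C3 (as other electrophiles do with 1) and a proton shift restores the aromatic ring. Slow addition and excess 1 suppress carbene dimerization and double alkylation.

**Step 2**
Reactants: 3 ethyl 2-[1-(triisopropylsilyl)pyrrol-3-yl]acetate
Product: 4 ethyl 2-(1H-pyrrol-3-yl)acetate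
Conditions: Bu4NF (1.1 equiv), THF, 0 °C, 15 min; aq. work-up
Reagents that add atoms: none
Why: Fluoride-induced N–Si cleavage (desilylation) driven by the strong Si–F bond; the ester is untouched at 0 °C, and the air-sensitive NH pyrrole is carried on at once.

**Step 3**
Reactants: 4 ethyl 2-(1H-pyrrol-3-yl)acetate
Product: 6 ethyl 2-(2-formyl-1H-pyrrol-3-yl)acetate, via iminium chloride 5 (not isolated)
Conditions: POCl3 (1.1 equiv), DMF (1.2 equiv), ClCH2CH2Cl, 0 °C to rt; then aq. NaOAc, 60 °C
Reagents that add atoms: N,N-dimethylformamide, CN(C)C=O; water, O
Why: Vilsmeier–Haack formylation; in a 3-alkyl NH-pyrrole the α-carbon next to the substituent (C2) should be preferred because its σ-complex places charge on the substituted carbon C3. The C5 isomer is the expected minor product; it is removed by chromatography and could not lactonize later in any case.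

**Step 4**
Reactants: 6 ethyl 2-(2-formyl-1H-pyrrol-3-yl)acetate
Product: 7 ethyl 2-(2-formyl-1-methylpyrrol-3-yl)acetate
Conditions: MeI (1.5 equiv), K2CO3 (2 equiv), DMF, rt
Reagents that add atoms: iodomethane, CI
Why: SN2 N-alkylation; the 2-formyl group makes N–H acidic enough for carbonate, a base too weak to enolize the ester methylene, so C-methylation should not compete.

**Step 5**
Reactants: 7 ethyl 2-(2-formyl-1-methylpyrrol-3-yl)acetate
Product: 8 2-(2-formyl-1-methylpyrrol-3-yl)acetic acid
Conditions: LiOH·H2O (1.5 equiv), THF/H2O (3:1), 0 °C to rt; then 1 M HCl to pH 3
Reagents that add atoms: lithium hydroxide, [Li+].[OH-]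
Why: Ester saponification by acyl–oxygen cleavage; the aldehyde is a vinylogous formamide without α-hydrogen and should be inert to cold hydroxide.

**Step 6**
Reactants: 8 2-(2-formyl-1-methylpyrrol-3-yl)acetic acid
Product: 10 1-methylpyrano[3,4-b]pyrrol-5(1H)-one, via mixed anhydride 9 (not isolated)
Conditions: Ac2O, 90 °C, 1 h; evaporate, rapid filtration through silica, use promptly
Reagents that add atoms: none
Why: Cyclodehydration (enol lactonization): in mixed anhydride 9 the nucleophilic formyl oxygen attacks the activated acyl carbon, acetate leaves, and loss of the methylene proton gives the pyranone. It is the same transformation that converts ortho-formylarylacetic acids into 2-benzopyran-3-ones, here giving a product stabilized by the pyrrole nitrogen.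

**Step 7**
Reactants: 10 1-methylpyrano[3,4-b]pyrrol-5(1H)-one; 11 bis(trimethylsilyl)acetylene
Product: 13 1-methyl-5,6-bis(trimethylsilyl)indole, via bridged lactone 12 (not isolated)
Conditions: 11 (10 equiv), 1,2-dichlorobenzene, sealed tube, 180 °C, Ar
Reagents that add atoms: none
Why: Compound 10 is a pyrrole-2,3-quinodimethane locked in its cisoid form, with C4=C3a–C7a=C7 as the diene, and a thermal Diels–Alder reaction with 11 should form C4–C5 and C6–C7 in one suprafacial event to give the 2-oxabicyclo[2.2.2]octadienone 12. The six-membered carbocycle is thus closed by a concerted [4+2] cycloaddition and not by a polar exo or endo ring closure. The two bridgehead stereocenters of 12 are fixed relative to each other by the bicycle and disappear when 12 expels carbon dioxide in a retro-[4+2] step, which is irreversible and leaves the benzo ring aromatic. The closest known reaction types are the alkyne cycloaddition and decarboxylation of pyrano[3,4-b]pyrrol-5(1H)-ones to indoles and the addition of 11 to simple 2-pyranones to give 1,2-bis(trimethylsilyl)benzenes. Periselectivity for the pyranone diene over the pyrrole ring follows from the fact that cycloaddition at C4 and C7 restores pyrrole aromaticity, whereas addition across the pyrrole would destroy it. No regiochemistry arises because 11 is symmetric. Alkyne 11 is bulky and not electron-poor, hence the high temperature; the large excess of 11 and moderate dilution are meant to keep self-reaction of 10 behind the cycloaddition.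

**Step 8**
Reactants: 13 1-methyl-5,6-bis(trimethylsilyl)indole
Product: 15 1-methyl-5,6-bis(trimethylsilyl)indole-3-carbaldehyde, via iminium chloride 14 (not isolated)
Conditions: POCl3 (1.2 equiv), DMF, 0 °C to rt; then 2 M aq. NaOH, 0 °C to rt
Reagents that add atoms: N,N-dimethylformamide, CN(C)C=O; water, O
Why: Vilsmeier–Haack formylation at C3, the most nucleophilic carbon of the indole; the chloroiminium ion is too weak an electrophile for ipso attack at C–Si, and the iminium salt 14 deactivates the ring against protodesilylation until basic hydrolysis.

**Step 9**
Reactants: 15 1-methyl-5,6-bis(trimethylsilyl)indole-3-carbaldehyde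
Product: 19 2-bromo-1-methyl-5,6-bis(trimethylsilyl)indole-3-carbaldehyde, via lithium amino alkoxide 16 (not isolated), via 2-lithio amino alkoxide 17 (not isolated), via 2-bromo amino alkoxide 18 (not isolated)
Conditions: Me2NCH2CH2N(Me)Li (1.1 equiv, from the diamine and n-BuLi), THF, −20 °C; n-BuLi (3 equiv), −20 °C, 3 h; BrCl2CCCl2Br (4 equiv), −78 °C to rt; aq. NH4Cl
Reagents that add atoms: 1,2-dibromo-1,1,2,2-tetrachloroethane, BrC(Cl)(Cl)C(Cl)(Cl)Br
Why: In situ protection of the aldehyde as an α-amino alkoxide followed by directed ortho-lithiation; the chelating side arm and the intrinsic acidity of indole C2–H place lithium at C2, positive bromine is transferred from the polyhaloethane, and work-up returns the aldehyde. Aryl–silicon bonds are inert to n-BuLi at −20 °C, and no aryl bromide is yet present to undergo exchange.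

**Step 10**
Reactants: 19 2-bromo-1-methyl-5,6-bis(trimethylsilyl)indole-3-carbaldehyde
Product: 21 2,5,6-tribromo-1-methylindole-3-carbaldehyde, via monobromo monosilyl aldehyde 20 (not isolated)
Conditions: Br2 (2.5 equiv), CH2Cl2, dark, 0 °C to rt (40 °C if the second exchange lags); aq. Na2S2O3
Reagents that add atoms: bromine, BrBr
Why: Twofold electrophilic ipso-bromodesilylation; attack at the silyl-bearing carbons gives β-silyl-stabilized arenium ions that lose the silyl group as its bromide, so no hydrogen bromide is formed. C5 and C6 are in any case the reactive benzo positions of a 3-acylindole, C2 and C3 are blocked, and the first exchange is helped by relief of the ortho-disilyl strain.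

## Compound list

1 | 1-(triisopropylsilyl)pyrrole | CC(C)[Si](C(C)C)(C(C)C)n1cccc1 | starting material
2 | ethyl diazoacetate | CCOC(=O)C=[N+]=[N-] | starting material
3 | ethyl 2-[1-(triisopropylsilyl)pyrrol-3-yl]acetate | CCOC(=O)Cc1ccn([Si](C(C)C)(C(C)C)C(C)C)c1 | intermediate
4 | ethyl 2-(1H-pyrrol-3-yl)acetate | CCOC(=O)Cc1cc[nH]c1 | intermediate
5 | {[3-(2-ethoxy-2-oxoethyl)-1H-pyrrol-2-yl]methylidene}dimethylammonium chloride (not isolated) | CCOC(=O)Cc1cc[nH]c1C=[N+](C)C.[Cl-] | intermediate
6 | ethyl 2-(2-formyl-1H-pyrrol-3-yl)acetate | CCOC(=O)Cc1cc[nH]c1C=O | intermediate
7 | ethyl 2-(2-formyl-1-methylpyrrol-3-yl)acetate | CCOC(=O)Cc1ccn(C)c1C=O | intermediate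
8 | 2-(2-formyl-1-methylpyrrol-3-yl)acetic acid | OC(=O)Cc1ccn(C)c1C=O | intermediate
9 | acetic 2-(2-formyl-1-methylpyrrol-3-yl)acetic anhydride (not isolated) | CC(=O)OC(=O)Cc1ccn(C)c1C=O | intermediate
10 | 1-methylpyrano[3,4-b]pyrrol-5(1H)-one | CN1C=CC2=CC(=O)OC=C12 | intermediate
11 | bis(trimethylsilyl)acetylene | C[Si](C)(C)C#C[Si](C)(C)C | starting material
12 | bridged lactone, racemic (not isolated): 2-oxabicyclo[2.2.2]oct-5-en-3-one whose bridgeheads are C7 and C4 of the later indole, fused across C7a–C3a to the 1-methylpyrrole ring, with trimethylsilyl groups on both alkene carbons | Cn1ccc2c1[C@@H]1OC(=O)[C@H]2C([Si](C)(C)C)=C1[Si](C)(C)C | intermediate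
13 | 1-methyl-5,6-bis(trimethylsilyl)indole | Cn1ccc2cc([Si](C)(C)C)c([Si](C)(C)C)cc21 | intermediate
14 | dimethyl{[1-methyl-5,6-bis(trimethylsilyl)indol-3-yl]methylidene}ammonium chloride (not isolated) | Cn1cc(C=[N+](C)C)c2cc([Si](C)(C)C)c([Si](C)(C)C)cc21.[Cl-] | intermediate
15 | 1-methyl-5,6-bis(trimethylsilyl)indole-3-carbaldehyde | Cn1cc(C=O)c2cc([Si](C)(C)C)c([Si](C)(C)C)cc21 | intermediate
16 | lithium {[2-(dimethylamino)ethyl](methyl)amino}[1-methyl-5,6-bis(trimethylsilyl)indol-3-yl]methanolate, racemic (not isolated) | Cn1cc(C(O[Li])N(C)CCN(C)C)c2cc([Si](C)(C)C)c([Si](C)(C)C)cc21 | intermediate
17 | C2-lithiated derivative of 16, racemic (not isolated) | Cn1c([Li])c(C(O[Li])N(C)CCN(C)C)c2cc([Si](C)(C)C)c([Si](C)(C)C)cc21 | intermediate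
18 | C2-brominated derivative of 16, racemic (not isolated) | Cn1c(Br)c(C(O[Li])N(C)CCN(C)C)c2cc([Si](C)(C)C)c([Si](C)(C)C)cc21 | intermediate
19 | 2-bromo-1-methyl-5,6-bis(trimethylsilyl)indole-3-carbaldehyde | Cn1c(Br)c(C=O)c2cc([Si](C)(C)C)c([Si](C)(C)C)cc21 | intermediate
20 | 2,5-dibromo-1-methyl-6-(trimethylsilyl)indole-3-carbaldehyde (not isolated) | Cn1c(Br)c(C=O)c2cc(Br)c([Si](C)(C)C)cc21 | intermediate
21 | 2,5,6-tribromo-1-methylindole-3-carbaldehyde | Cn1c(Br)c(C=O)c2cc(Br)c(Br)cc21 | target

## Step count and least certain steps

Total step count: 10. Longest linear sequence: 10 steps (1 to 21); 2 and 11 enter as purchased reagents.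

**Step 7 (key step).** The most likely failure is that the cycloaddition is too slow. Alkyne 11 is bulky and not electron-poor, while the diene is electron-rich, so thermal self-reaction and oligomerization of 10 could consume the diene before 11 adds. The fallback sets out from 10 and changes the ipso-replaceable element from silicon to boron. 10 is heated with 1,2-bis(4,4,5,5-tetramethyl-1,3,2-dioxaborolan-2-yl)ethyne F1, a planar alkyne with π-acceptor substituents of the kind known to add to 2-pyranones. After loss of carbon dioxide this should give 1-methyl-5,6-bis(4,4,5,5-tetramethyl-1,3,2-dioxaborolan-2-yl)indole F2. Vilsmeier–Haack formylation gives the 3-carbaldehyde F3. Zincation at C2 with TMP2Zn·2MgCl2·2LiCl, a base that tolerates aldehydes and boronic esters, followed by N-bromosuccinimide, gives the 2-bromo aldehyde F4. Copper-mediated bromodeboronation of both boronic esters (CuBr2, MeOH/H2O, 80 °C) then rejoins the route at 21.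

**Step 6.** The pyranone 10 has no substituent at C7 and is an enol lactone of an aldehyde. Hydrolytic ring opening on silica or in moist air, and oligomerization on concentration, are the likely losses. The fallback sets out from 8 and avoids isolation altogether: 8 is heated with Ac2O and a large excess of 11 in a sealed tube, so that 10 is generated in the presence of its trap and consumed as it forms. The route is rejoined at 13.

**Step 10.** The second silicon–bromine exchange may stall, because the ring of 20 is deactivated by the formyl group, the C2 bromine and the first aryl bromine. Traces of hydrogen bromide from moisture may also cause protodesilylation, so that one bromine is missing. The fallback sets out from 15 and moves the exchange ahead of the C2 bromination, onto the more electron-rich ring. Br2 in CH2Cl2 should convert 15 into 5,6-dibromo-1-methylindole-3-carbaldehyde F5 (the structure labelled A1 above). C2 is then metalated with TMP2Zn·2MgCl2·2LiCl, which does not undergo halogen–metal exchange with aryl bromides, and the arylzinc is quenched with Br2 to rejoin the route at 21.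

**Step 3.** Poor positional selectivity is the risk: formylation at C5 could compete with the wanted attack at C2, since the ester-bearing methylene group activates C2 only weakly. The fallback sets out from 4 and delivers the one-carbon unit intramolecularly. N-methylation (NaH, 1.0 equiv, MeI, THF, 0 °C) gives ethyl 2-(1-methylpyrrol-3-yl)acetate F6, and saponification gives 2-(1-methylpyrrol-3-yl)acetic acid F7. Treatment with acetic formic anhydride F8 and BF3·OEt2 in CH2Cl2 should form the side-chain formic anhydride. Its formyl carbon can reach only C2, through a six-membered transition state, and dehydration of the resulting cyclic acyloxy carbinol gives the pyranone directly. The route is rejoined at 10.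

**Step 1.** Loss of positional selectivity in the carbenoid attack (C2 against C3) and carbene dimerization are the risks. The fallback sets out from 1 and fixes the position by halogenation. N-Bromosuccinimide in THF at −78 °C gives 3-bromo-1-(triisopropylsilyl)pyrrole F9. A Negishi-type coupling under zerovalent palladium (Pd2(dba)3, XPhos, THF, 60 °C) with the Reformatsky reagent ethyl (bromozincio)acetate F10 then rejoins the route at 3.

## Further compounds

F1 | step 7 | 1,2-bis(4,4,5,5-tetramethyl-1,3,2-dioxaborolan-2-yl)ethyne | CC1(C)OB(OC1(C)C)C#CB1OC(C)(C)C(C)(C)O1
F2 | step 7 | 1-methyl-5,6-bis(4,4,5,5-tetramethyl-1,3,2-dioxaborolan-2-yl)indole | Cn1ccc2cc(B3OC(C)(C)C(C)(C)O3)c(B3OC(C)(C)C(C)(C)O3)cc21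
F3 | step 7 | 1-methyl-5,6-bis(4,4,5,5-tetramethyl-1,3,2-dioxaborolan-2-yl)indole-3-carbaldehyde | Cn1cc(C=O)c2cc(B3OC(C)(C)C(C)(C)O3)c(B3OC(C)(C)C(C)(C)O3)cc21
F4 | step 7 | 2-bromo-1-methyl-5,6-bis(4,4,5,5-tetramethyl-1,3,2-dioxaborolan-2-yl)indole-3-carbaldehyde | Cn1c(Br)c(C=O)c2cc(B3OC(C)(C)C(C)(C)O3)c(B3OC(C)(C)C(C)(C)O3)cc21
F0 | step 6 | none | none
F5 | step 10 | 5,6-dibromo-1-methylindole-3-carbaldehyde | Cn1cc(C=O)c2cc(Br)c(Br)cc21
F6 | step 3 | ethyl 2-(1-methylpyrrol-3-yl)acetate | CCOC(=O)Cc1ccn(C)c1
F7 | step 3 | 2-(1-methylpyrrol-3-yl)acetic acid | OC(=O)Cc1ccn(C)c1
F8 | step 3 | acetic formic anhydride | CC(=O)OC=O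
F9 | step 1 | 3-bromo-1-(triisopropylsilyl)pyrrole | CC(C)[Si](C(C)C)(C(C)C)n1ccc(Br)c1
F10 | step 1 | ethyl (bromozincio)acetate | CCOC(=O)C[Zn]Br
A1 | alternative 1 | 5,6-dibromo-1-methylindole-3-carbaldehyde | Cn1cc(C=O)c2cc(Br)c(Br)cc21
A2 | alternative 1 | (E)-3-[(4,5-dibromo-2-iodophenyl)(methyl)amino]prop-2-enal | CN(/C=C/C=O)c1cc(Br)c(Br)cc1I
A3 | alternative 2 | 5,6-dibromo-1-methylindole | Cn1ccc2cc(Br)c(Br)cc21
A4 | alternative 2 | (Z)-2,3-dibromo-4-(1-methylpyrrol-2-yl)but-2-enal | Cn1cccc1C/C(Br)=C(/Br)C=O
A5 | alternative 2 | mucobromic acid (3,4-dibromo-5-hydroxyfuran-2(5H)-one) | OC1OC(=O)C(Br)=C1Br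
A6 | alternative 2 | 1-methylpyrrole | Cn1cccc1
A7 | alternative 3 | 2,5,6-tribromo-1-methylindole | Cn1c(Br)cc2cc(Br)c(Br)cc21
A8 | alternative 3 | 4,5-dibromo-2-(2,2-dibromovinyl)-N-methylaniline | CNc1cc(Br)c(Br)cc1C=C(Br)Br
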